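Starting with the easy step: whatever has left starting material counts as reacted, so I follow the starting material and leave the target aside.

| flask | starting material | second substrate | free enzyme | remark | time |
|---|---|---|---|---|---|
| west | 0.10 M | 1 equiv | 0.029 mol% | run made earlier |  |
| east | 0.10 M | 1.5 equiv | 0.029 mol% | run made earlier |  |
| Thursday's | 0.10 M | 1.20 equiv | 0.029 mol% |  | 40 min |
| Wednesday's | 0.10 M | 2.40 equiv | 0.029 mol% |  | 40 min |

| run | time / min | starting material / % | target / % |
|---|---|---|---|
| west | 1.33 | 97.7 | 0 |
| west | 4.00 | 93.7 | 2.5 |
| west | 8.00 | 91.5 | 4.5 |
| west | 10.0 | 90.7 | 5.3 |
| west | 15.0 | 84.4 | 10.3 |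
| west | 20.0 | 79.4 | 11.2 |
| east | 1.50 | 97.7 | 0.5 |
| east | 2.50 | 95.5 | 2.8 |
| east | 4.00 | 95.7 | 3.5 |
| east | 8.00 | 88.5 | 5.9 |
| east | 12.0 | 84.1 | 11.6 |
| east | 20.0 | 75.3 | 15.0 |

(standard deviation of a reading: 1 percentage point)

- part of the starting material that has reacted at the end, Thursday's
- part of the starting material that has reacted at the end, Wednesday's
- what raising the equivalents of second substrate from its lowest to its highest value here does to the part of the starting material that has reacted (changes below 5 percentage points count as none) (it rises / no change / it falls)

- the earlier runs were read with a standard deviation of 1 percentage point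
- what has gone from starting material into another species counts as reacted, even if it can come back

The last readings, both at 20.0 min, leave 79.4% in the west run and 75.3% in the east run. If each flask loses a steady share of what it holds, these give decay constants of 0.0115 min⁻¹ and 0.0142 min⁻¹.

I assume that, across these flasks, more second substrate does not slow the loss and does not speed it more than in proportion. Thursday's, at 1.20 equiv, lies between the two runs, so its bracket at 40 min runs from 36.9% with the west constant to 43.3% with the east constant. Wednesday's, at 2.40 equiv, lies beyond both, so its floor is that same east figure, and its ceiling, with the east constant scaled in proportion to the equivalents, is 59.7%.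

To tighten this, I compare the two constants. Their ratio, set against the ratio of equivalents, gives 0.510, the apparent order in second substrate: the power of the equivalents that turns one constant into the other. It is a rough reading, since it rests on two readings with a scatter of 1 percentage point. Applied to the west constant, it gives me 39.7% for Thursday's and 51.4% for Wednesday's.

The forecast gives 40% and 52%, and says it rises, on the ground that “The rate rises less than proportionally with second substrate”.

The flask gives 39.7% for Thursday's and 51.4% for Wednesday's, so the answer on the trend is it rises: Wednesday's stands 12 points above Thursday's. With the time and the other amounts held, Wednesday's answer moves by 5 points at a free enzyme loading of 0.025 mol% or 0.033 mol%, so the loading needs watching. The constant implied by Wednesday's result, over that implied by Thursday's, is 1.43, against 1.42 from the apparent order.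

    starting material + first product ⇌ idle adduct, settled at all times (K = 17.0 L mol⁻¹)
    first complex → loaded enzyme + first product (k = 8.80 s⁻¹)
    starting material + free enzyme ⇌ first complex (K = 16.0 L mol⁻¹, k = 50.0 L mol⁻¹ s⁻¹)
    second complex ⇌ free enzyme + target (K = 0.110 M, k = 1.50 s⁻¹)
    second substrate + loaded enzyme ⇌ second complex (K = 4.90 L mol⁻¹, k = 92.0 L mol⁻¹ s⁻¹)

For the neighbour flask, Thursday's with 3.00 equiv, the apparent order gives 55.4% at 40 min. The computed result is 54.4%.

The data stem from a simulated flask on assumed constants; scatter was added.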